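**Retrosynthetic overview**

1. Target 38 ⇐ ring A enone (from a C1 silyl enol ether), C6 aldehyde (from a silyl ether) and 15‑OH/16,17‑epoxide (from a 16‑methylene‑15‑ketone) ⇐ bicyclo[3.2.1]oct‑11‑en‑15‑one 29.
2. Key disconnection: C11–C12 of ring C, the one ring‑C bond of the bicyclo[3.2.1]octane that touches neither quaternary C8 nor a bridgehead bond (it lies between the C9 methine and bridgehead C13) ⇒ metathesis of the C9 and C13 vinyl groups of spiro‑cyclopentanone 28.
3. Ring D ⇐ C8–C15 Claisen‑type closure onto a Weinreb amide; C13 ⇐ Ir‑catalysed allylic alkylation; C14 ⇐ C8 allylation; C9 vinyl ⇐ cuprate addition to unsaturated spirolactone 13.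
4. Spirolactone ⇐ ring A formyl enone 5 + methyl 2‑chloroacrylate (sets quaternary C10); C5 ⇐ Rh‑catalysed desymmetrising vinylation of dienone 2.
5. Ring order: A (from 1) → lactone → D → C (key step) → epoxide.

Key step: step 18

Remark: carbon atoms carry the ent‑kaurane numbers of the target throughout (ring A C1–C5, C10; C6 on C5; lactone C10–C20–O–C7(=O)–C8–C9; ring C C8, C9, C11–C14; ring D C8, C14, C13, C16, C15; C17 on C16).
Remark: the sense of induction of each chiral catalyst is assigned by the accepted model for that catalyst; the other ligand enantiomer would be used if the opposite sense were found.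
Remark: 7–12 are mixtures at the chlorine‑bearing carbon and 24–27 at C8; both centres are removed or set again later, so the mixtures converge.

**Route**

Step 1
Reactants: 1 4,4-dimethylcyclohex-2-en-1-one
Product: 2 4,4-dimethylcyclohexa-2,5-dien-1-one
Conditions: DDQ, dioxane, reflux
Reagents that add atoms: none
Why: Quinone dehydrogenation of an enone to the cross‑conjugated dienone, which cannot aromatise because C4 is quaternary.

Step 2
Reactants: 2 4,4-dimethylcyclohexa-2,5-dien-1-one; 3 potassium vinyltrifluoroborate
Product: 4 (5R)-5-ethenyl-4,4-dimethylcyclohex-2-en-1-one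
Conditions: [Rh(cod)2]BF4 (3 mol %), (R)-BINAP, 3 (1.1 equiv), toluene/H2O, 90 °C
Reagents that add atoms: none
Why: Rhodium‑catalysed asymmetric 1,4‑addition of an alkenylboron reagent (Hayashi–Miyaura reaction), in which the two enone units of 2 are homotopic, the (R)-BINAP complex selects one enone face and so sets C5, and the more hindered mono‑adduct should resist a second addition.

Step 3
Reactants: 4 (5R)-5-ethenyl-4,4-dimethylcyclohex-2-en-1-one
Product: 5 (5R)-5-ethenyl-6-(hydroxymethylidene)-4,4-dimethylcyclohex-2-en-1-one
Conditions: LiN(i-Pr)2, THF, −78 °C; HCO2CH2CF3; aq. HCl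
Reagents that add atoms: 2,2,2-trifluoroethyl formate, O=COCC(F)(F)F
Why: Kinetic deprotonation at the only enolisable position (C10, the ring A enone acting as a blocking group) and Claisen formylation give the hydroxymethylidene ketone regiospecifically.

Step 4
Reactants: 5 (5R)-5-ethenyl-6-(hydroxymethylidene)-4,4-dimethylcyclohex-2-en-1-one; 6 methyl 2-chloroprop-2-enoate
Product: 7 methyl 2-chloro-3-[(1S,6R)-6-ethenyl-1-formyl-5,5-dimethyl-2-oxocyclohex-3-en-1-yl]propanoate
Conditions: Et3N (0.2 equiv), CH2Cl2, 0 °C to rt
Reagents that add atoms: none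
Why: Amine‑catalysed Michael addition of the 2‑formyl ketone enol to the activated acrylate, which should approach C10 anti to the adjacent pseudoaxial C5 vinyl group and so place the C9 arm trans to C6 and the formyl carbon (C20) cis to it.

Step 5
Reactants: 7 Michael adduct
Product: 10 8-chloro spirolactone alcohol with ring A enone, via dialdehyde 8 (not isolated), via diol ester 9 (not isolated)
Conditions: O3, CH2Cl2/MeOH, −78 °C; Me2S; NaBH4, −78 to −40 °C; then p-TsOH (cat.), CH2Cl2, rt
Reagents that add atoms: ozone, [O-][O+]=O
Why: Ozonolysis cleaves the monosubstituted alkene much faster than the electron‑poor enone, borohydride at low temperature reduces the two aldehydes but not the hindered conjugated ketone or the ester, and acid‑catalysed lactonisation through the C20 hydroxyl closes the six‑membered ring in preference to a seven‑membered ring through the C6 hydroxyl.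

Step 6
Reactants: 10 8-chloro spirolactone alcohol
Product: 11 C6 tert-butyldimethylsilyl ether of 10
Conditions: t-BuMe2SiOTf, 2,6-lutidine, CH2Cl2, −78 °C
Reagents that add atoms: tert-butyldimethylsilyl trifluoromethanesulfonate, CC(C)(C)[Si](C)(C)OS(=O)(=O)C(F)(F)F
Why: Silylation of the primary alcohol with a silyl triflate and a hindered base, conditions too mild to dehydrochlorinate the α‑chloro lactone.

Step 7
Reactants: 11 silyl ether with ring A enone
Product: 12 8-chloro spirolactone with saturated ring A ketone
Conditions: H2 (1 atm), Rh/Al2O3, EtOAc, rt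
Reagents that add atoms: none
Why: Heterogeneous hydrogenation of the disubstituted enone C=C on rhodium, a metal that is slow in hydrogenolysis of an aliphatic C–Cl bond in the absence of base.

Step 8
Reactants: 12 8-chloro spirolactone ketone
Product: 13 8,9-unsaturated spirolactone ketone
Conditions: DBU, toluene, 80 °C
Reagents that add atoms: none
Why: E2 dehydrochlorination of an α‑chloro δ‑lactone, which has β‑hydrogens only at C9, is the classical entry to 5,6‑dihydropyran‑2‑ones and needs no strong base that would enolise the C1 ketone.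

Step 9
Reactants: 13 8,9-unsaturated spirolactone ketone; 14 vinylmagnesium bromide
Product: 16 9-vinyl spirolactone ketone, via silyl ketene acetal 15 (not isolated)
Conditions: 14 (2 equiv), CuBr·SMe2 (20 mol %), Me3SiCl, THF, −78 °C; aq. NH4Cl
Reagents that add atoms: none
Why: Copper‑catalysed conjugate addition of the Grignard reagent accelerated by Me3SiCl, in which the vinyl group should be delivered to C9 from the face of the flat C1 carbonyl, away from C5 and its silyloxymethyl arm, while the hindered C1 ketone is left alone at −78 °C.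

Step 10
Reactants: 17 (E)-but-2-ene-1,4-diol
Product: 18 (E)-4-hydroxybut-2-en-1-yl methyl carbonate
Conditions: ClCO2Me (1 equiv), pyridine, CH2Cl2, 0 °C, excess 17
Reagents that add atoms: methyl chloroformate, COC(Cl)=O
Why: Statistical mono‑acylation of a symmetric diol, made selective by the excess of diol.

Step 11
Reactants: 18 (E)-4-hydroxybut-2-en-1-yl methyl carbonate
Product: 19 (E)-4-bromobut-2-en-1-yl methyl carbonate
Conditions: CBr4, PPh3, CH2Cl2, 0 °C
Reagents that add atoms: carbon tetrabromide, BrC(Br)(Br)Br
Why: Appel bromination of a primary allylic alcohol under neutral conditions that leave the carbonate intact.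

Step 12
Reactants: 20 methyl 3-chloro-3-oxopropanoate
Product: 21 methyl 3-[methoxy(methyl)amino]-3-oxopropanoate
Conditions: MeNH(OMe)·HCl, pyridine, CH2Cl2, 0 °C
Reagents that add atoms: N,O-dimethylhydroxylamine hydrochloride, CNOC.Cl
Why: Acylation of the hydroxylamine by the acid chloride (Weinreb amide formation).

Step 13
Reactants: 16 9-vinyl spirolactone ketone; 19 (E)-4-bromobut-2-en-1-yl methyl carbonate
Product: 24 C8-allylated lactone ketone bearing the allylic methyl carbonate, via trimethylsilyl enol ether 22 (not isolated), via alkylated silyl enol ether 23 (not isolated)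
Conditions: Me3SiOTf, Et3N, CH2Cl2, −20 °C; LiN(i-Pr)2, THF, −78 °C; 19, DMPU, −78 to −40 °C; AcOH/THF/H2O, 0 °C
Reagents that add atoms: none
Why: Temporary masking of the more acidic C1 ketone as its silyl enol ether lets the amide base form the lactone enolate, which undergoes SN2 alkylation at C8 by the allylic bromide faster than it attacks the carbonate, and either C8 epimer serves because C8 is enolised again in step 17.

Step 14
Reactants: 24 allylic carbonate; 21 methyl 3-[methoxy(methyl)amino]-3-oxopropanoate
Product: 25 branched malonamate with the C13 vinyl group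
Conditions: [Ir(cod)Cl]2 (2 mol %), binaphthyl N,N-bis(1-phenylethyl)phosphoramidite (4 mol %), TBD (8 mol %), THF, rt to 50 °C
Reagents that add atoms: none
Why: Iridium‑catalysed asymmetric allylic alkylation with a stabilised malonate‑type nucleophile, which attacks the substituted allyl terminus to give the branched product with a terminal vinyl group, C13 being set by the phosphoramidite ligand (catalyst control) in the sense that later places this vinyl group cis to C9 across ring D.

Step 15
Reactants: 25 branched malonamate
Product: 26 lactone ketone with the C13 vinyl Weinreb amide arm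
Conditions: LiCl, H2O, DMSO, 130 °C
Reagents that add atoms: none
Why: Krapcho dealkoxycarbonylation, in which chloride demethylates the ester and the carboxylate loses CO2, while the neopentyl lactone carbon C20 is not attacked.

Step 16
Reactants: 26 lactone ketone with Weinreb amide arm
Product: 27 C1 tert-butyldimethylsilyl enol ether of 26
Conditions: t-BuMe2SiOTf (1.1 equiv), Et3N, CH2Cl2, −20 to 0 °C
Reagents that add atoms: tert-butyldimethylsilyl trifluoromethanesulfonate, CC(C)(C)[Si](C)(C)OS(=O)(=O)C(F)(F)F
Why: Soft enolisation converts the ketone, enolisable only towards C2, into its silyl enol ether faster than the lactone or amide, which protects C1 from base and hydride and is the later precursor of the ring A enone.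

Step 17
Reactants: 27 silyl enol ether with Weinreb amide arm
Product: 28 spirolactone spiro-cyclopentanone with vinyl groups on C9 and C13
Conditions: LiN(SiMe3)2 (2 equiv), THF, −78 to 0 °C; aq. NH4Cl
Reagents that add atoms: none
Why: Claisen‑type intramolecular acylation (5‑exo‑trig) of the lactone enolate by the Weinreb amide, in which the silazide deprotonates the lactone but not the less acidic amide, the chelated tetrahedral adduct persists until work‑up so that no retro‑Claisen can occur, and the tether should close on the H9 face, opposite the C9 vinyl and C1 silyloxy groups, placing C15 trans and C14 cis to the C9 vinyl group and hence the C13 vinyl group cis to C9.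

Step 18
Reactants: 28 spirolactone spiro-cyclopentanone diene
Product: 29 bicyclo[3.2.1]oct-11-en-15-one spirolactone
Conditions: second-generation Grubbs catalyst (5 mol %), CH2Cl2 (2 mM), 40 °C
Reagents that add atoms: none
Why: The ruthenium alkylidene should load on the more accessible C13 vinyl group, add [2+2] across the C9 vinyl group held nearby and cyclorevert with loss of ethylene to give the C11=C12 alkene. The closest known reaction type is ring‑closing olefin metathesis of cis‑1,3‑dialkenyl cycloalkanes to bridged bicycloalkenes. Ring C closes as a six‑membered cycloalkene that bridges C8 and C13 of ring D, so that rings C and D together form a bicyclo[3.2.1]oct‑2‑ene. No stereocentre is created, and C8, C9 and C13 are spectators. Ring closure must win over cross‑metathesis, which is secured by the cis relation of the C13 vinyl group and the C9 arm across ring D (steps 14 and 17), by the lactone ring that holds the C9 vinyl group gauche to C14, and by high dilution. The trisubstituted silyl enol ether and the carbonyl groups are inert to the catalyst.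

Step 19
Reactants: 29 bicyclo[3.2.1]oct-11-en-15-one spirolactone
Product: 30 11,12-dihydro ketone
Conditions: 2-nitrobenzenesulfonylhydrazide, Et3N, CH2Cl2, rt
Reagents that add atoms: none
Why: Diimide reduction transfers hydrogen to the strained, unhindered disubstituted alkene and leaves the trisubstituted silyl enol ether and the carbonyl groups untouched.

Step 20
Reactants: 30 11,12-dihydro ketone
Product: 33 16-methylene-15-ketone, via Mannich base 31 (not isolated), via methiodide 32 (not isolated)
Conditions: LiN(SiMe3)2, THF, −78 °C; CH2=NMe2 iodide, −78 °C to rt; MeI, CH2Cl2; aq. NaHCO3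
Reagents that add atoms: dimethylmethyleneammonium iodide, C=[N+](C)C.[I-]
Why: Mannich reaction of the C15 ketone enolate (enolisable only at C16) with the iminium salt, then quaternisation and elimination of trimethylamine, is the standard α‑methylenation of a ketone.

Step 21
Reactants: 33 16-methylene-15-ketone
Product: 34 15-hydroxy-16-methylene compound
Conditions: NaBH4, CeCl3·7H2O, MeOH, −78 °C
Reagents that add atoms: none
Why: Luche 1,2‑reduction of the enone, in which hydride should arrive from the exo face of the two‑carbon bridge (the C14 side, the endo face being screened by the C11 methylene) to give the endo 15‑alcohol of the target, while the lactone and the silyl enol ether are inert.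

Step 22
Reactants: 34 15-hydroxy-16-methylene compound
Product: 35 ring A 2-en-1-one
Conditions: Pd(OAc)2 (1.2 equiv), MeCN, rt
Reagents that add atoms: none
Why: Saegusa–Ito oxidation, in which the silyl enol ether transfers its enolate to divalent palladium and β‑hydride elimination from C3 delivers the C2=C3 enone.

Step 23
Reactants: 35 ring A enone allylic alcohol
Product: 36 16,17-epoxy-15-alcohol
Conditions: VO(acac)2 (5 mol %), t-BuOOH, CH2Cl2, 0 °C to rt
Reagents that add atoms: tert-butyl hydroperoxide, CC(C)(C)OO
Why: Vanadium‑catalysed hydroxyl‑directed epoxidation delivers oxygen to the 16(17)‑alkene on the face of the C15 hydroxyl, setting C16 with epoxide oxygen and hydroxyl cis, and the electron‑poor ring A enone does not react.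

Step 24
Reactants: 36 16,17-epoxy-15-alcohol silyl ether
Product: 37 C6 primary alcohol
Conditions: Bu4NF, AcOH, THF, 0 °C to rt
Reagents that add atoms: none
Why: Fluoride cleavage of the primary silyl ether, buffered with acetic acid so that neither retro‑aldol cleavage of the β‑hydroxy lactone nor Payne rearrangement of the epoxy alcohol is triggered.

Step 25
Reactants: 37 C6 primary alcohol
Product: 38 CNP0537841.1
Conditions: TEMPO (10 mol %), PhI(OAc)2, CH2Cl2, rt
Reagents that add atoms: none
Why: Oxoammonium (TEMPO) oxidation selects the primary alcohol over the hindered secondary C15 alcohol, and the mild conditions should not epimerise C5.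

**Compound list**

1 | 4,4-dimethylcyclohex-2-en-1-one | CC1(C)CCC(=O)C=C1 | starting material
2 | 4,4-dimethylcyclohexa-2,5-dien-1-one | CC1(C)C=CC(=O)C=C1 | intermediate
3 | potassium vinyltrifluoroborate | [K+].F[B-](F)(F)C=C | starting material
4 | (5R)-5-ethenyl-4,4-dimethylcyclohex-2-en-1-one | CC1(C)C=CC(=O)C[C@@H]1C=C | intermediate
5 | (5R)-5-ethenyl-6-(hydroxymethylidene)-4,4-dimethylcyclohex-2-en-1-one (enol form of the C10 formyl ketone) | CC1(C)C=CC(=O)C(=CO)[C@@H]1C=C | intermediate
6 | methyl 2-chloroprop-2-enoate | C=C(Cl)C(=O)OC | starting material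
7 | methyl 2-chloro-3-[(1S,6R)-6-ethenyl-1-formyl-5,5-dimethyl-2-oxocyclohex-3-en-1-yl]propanoate (C9 arm trans to the C5 vinyl group; both epimers at CHCl) | CC1(C)C=CC(=O)[C@@](C=O)(CC(Cl)C(=O)OC)[C@@H]1C=C | intermediate
8 | dialdehyde: 7 with the vinyl group cleaved to the C6 aldehyde | CC1(C)C=CC(=O)[C@@](C=O)(CC(Cl)C(=O)OC)[C@@H]1C=O | intermediate
9 | diol ester: C6 and C20 hydroxymethyl groups, cis on ring A | CC1(C)C=CC(=O)[C@@](CO)(CC(Cl)C(=O)OC)[C@@H]1CO | intermediate
10 | 8-chloro spirolactone alcohol (ring A 2-en-1-one; δ-lactone C10–C20–O–C7(=O)–C8HCl–C9H2; C6 hydroxymethyl cis to C20) | CC1(C)C=CC(=O)[C@]2(COC(=O)C(Cl)C2)[C@@H]1CO | intermediate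
11 | C6 tert-butyldimethylsilyl ether of 10 | CC1(C)C=CC(=O)[C@]2(COC(=O)C(Cl)C2)[C@@H]1CO[Si](C)(C)C(C)(C)C | intermediate
12 | 8-chloro spirolactone with saturated ring A 1-ketone | CC1(C)CCC(=O)[C@]2(COC(=O)C(Cl)C2)[C@@H]1CO[Si](C)(C)C(C)(C)C | intermediate
13 | 8,9-unsaturated spirolactone ketone | CC1(C)CCC(=O)[C@]2(COC(=O)C=C2)[C@@H]1CO[Si](C)(C)C(C)(C)C | intermediate
14 | vinylmagnesium bromide | C=C[Mg]Br | starting material
15 | trimethylsilyl ketene acetal of lactone 16 | CC1(C)CCC(=O)[C@]2(COC(O[Si](C)(C)C)=C[C@H]2C=C)[C@@H]1CO[Si](C)(C)C(C)(C)C | intermediate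
16 | 9-vinyl spirolactone ketone (vinyl on the C1 face of the lactone, trans to C5) | CC1(C)CCC(=O)[C@]2(COC(=O)C[C@H]2C=C)[C@@H]1CO[Si](C)(C)C(C)(C)C | intermediate
17 | (E)-but-2-ene-1,4-diol | OC/C=C/CO | starting material
18 | (E)-4-hydroxybut-2-en-1-yl methyl carbonate | COC(=O)OC/C=C/CO | intermediate
19 | (E)-4-bromobut-2-en-1-yl methyl carbonate | COC(=O)OC/C=C/CBr | intermediate
20 | methyl 3-chloro-3-oxopropanoate | COC(=O)CC(Cl)=O | starting material
21 | methyl 3-[methoxy(methyl)amino]-3-oxopropanoate | COC(=O)CC(=O)N(C)OC | intermediate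
22 | C1 trimethylsilyl enol ether of 16 | CC1(C)CC=C(O[Si](C)(C)C)[C@]2(COC(=O)C[C@H]2C=C)[C@@H]1CO[Si](C)(C)C(C)(C)C | intermediate
23 | C8-alkylated trimethylsilyl enol ether (C8 epimers) | CC1(C)CC=C(O[Si](C)(C)C)[C@]2(COC(=O)C(C/C=C/COC(=O)OC)[C@H]2C=C)[C@@H]1CO[Si](C)(C)C(C)(C)C | intermediate
24 | C8-[(E)-4-(methoxycarbonyloxy)but-2-enyl] 9-vinyl spirolactone ketone (C8 epimers) | CC1(C)CCC(=O)[C@]2(COC(=O)C(C/C=C/COC(=O)OC)[C@H]2C=C)[C@@H]1CO[Si](C)(C)C(C)(C)C | intermediate
25 | branched malonamate: C13 bears vinyl and CH(CO2Me)C(O)N(OMe)Me (epimers at C8 and C16) | CC1(C)CCC(=O)[C@]2(COC(=O)C(C[C@@H](C=C)C(C(=O)OC)C(=O)N(C)OC)[C@H]2C=C)[C@@H]1CO[Si](C)(C)C(C)(C)C | intermediate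
26 | lactone ketone with C8–CH2–CH(vinyl)–CH2–C(O)N(OMe)Me arm (C8 epimers) | CC1(C)CCC(=O)[C@]2(COC(=O)C(C[C@@H](C=C)CC(=O)N(C)OC)[C@H]2C=C)[C@@H]1CO[Si](C)(C)C(C)(C)C | intermediate
27 | C1 tert-butyldimethylsilyl enol ether of 26 (C8 epimers) | CC1(C)CC=C(O[Si](C)(C)C(C)(C)C)[C@]2(COC(=O)C(C[C@@H](C=C)CC(=O)N(C)OC)[C@H]2C=C)[C@@H]1CO[Si](C)(C)C(C)(C)C | intermediate
28 | spirolactone spiro-cyclopentanone with vinyl groups on C9 and C13 (C13 vinyl cis to C9 across ring D; C1 silyl enol ether) | CC1(C)CC=C(O[Si](C)(C)C(C)(C)C)[C@]2(COC(=O)[C@@]3(C[C@@H](C=C)CC3=O)[C@H]2C=C)[C@@H]1CO[Si](C)(C)C(C)(C)C | intermediate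
29 | bicyclo[3.2.1]oct-11-en-15-one spirolactone (C1 silyl enol ether) | CC1(C)CC=C(O[Si](C)(C)C(C)(C)C)[C@]2(COC(=O)[C@@]34C[C@@H](C=C[C@@H]23)CC4=O)[C@@H]1CO[Si](C)(C)C(C)(C)C | intermediate
30 | 11,12-dihydro 15-ketone | CC1(C)CC=C(O[Si](C)(C)C(C)(C)C)[C@]2(COC(=O)[C@@]34C[C@@H](CC[C@@H]23)CC4=O)[C@@H]1CO[Si](C)(C)C(C)(C)C | intermediate
31 | Mannich base: 16-(dimethylaminomethyl)-15-ketone (C16 epimers) | CC1(C)CC=C(O[Si](C)(C)C(C)(C)C)[C@]2(COC(=O)[C@@]34C[C@@H](CC[C@@H]23)C(CN(C)C)C4=O)[C@@H]1CO[Si](C)(C)C(C)(C)C | intermediate
32 | methiodide of 31 | CC1(C)CC=C(O[Si](C)(C)C(C)(C)C)[C@]2(COC(=O)[C@@]34C[C@@H](CC[C@@H]23)C(C[N+](C)(C)C)C4=O)[C@@H]1CO[Si](C)(C)C(C)(C)C.[I-] | intermediate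
33 | 16-methylene-15-ketone | CC1(C)CC=C(O[Si](C)(C)C(C)(C)C)[C@]2(COC(=O)[C@@]34C[C@@H](CC[C@@H]23)C(=C)C4=O)[C@@H]1CO[Si](C)(C)C(C)(C)C | intermediate
34 | endo 15-alcohol with 16-methylene | CC1(C)CC=C(O[Si](C)(C)C(C)(C)C)[C@]2(COC(=O)[C@@]34C[C@@H](CC[C@@H]23)C(=C)[C@H]4O)[C@@H]1CO[Si](C)(C)C(C)(C)C | intermediate
35 | ring A 2-en-1-one with 15-alcohol and 16-methylene | CC1(C)C=CC(=O)[C@]2(COC(=O)[C@@]34C[C@@H](CC[C@@H]23)C(=C)[C@H]4O)[C@@H]1CO[Si](C)(C)C(C)(C)C | intermediate
36 | 16,17-epoxy-15-alcohol, C6 silyl ether (epoxide oxygen cis to 15-OH) | CC1(C)C=CC(=O)[C@]2(COC(=O)[C@@]34C[C@@H](CC[C@@H]23)[C@]2(CO2)[C@H]4O)[C@@H]1CO[Si](C)(C)C(C)(C)C | intermediate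
37 | C6 primary alcohol | CC1(C)C=CC(=O)[C@]2(COC(=O)[C@@]34C[C@@H](CC[C@@H]23)[C@]2(CO2)[C@H]4O)[C@@H]1CO | intermediate
38 | CNP0537841.1 | CC1(C)C=CC(=O)[C@]2(COC(=O)[C@@]34C[C@@H](CC[C@@H]23)[C@]2(CO2)[C@H]4O)[C@@H]1C=O | target

**Step count and risks**

Total step count: 25. Longest linear sequence: 22 steps (steps 1–9 and 13–25).

Steps most likely to fail:

1. Step 17 (spiro‑annulation of ring D). The closure may show poor facial selectivity at C8, the amide carbon entering on the side of the C9 vinyl group, or the amide side may be deprotonated in competition. Fallback: the order of the two ring closures is exchanged. Setting out from 27, ring‑closing metathesis with the second‑generation Grubbs catalyst (CH2Cl2, 40 °C) would join the two vinyl groups first, an unstrained six‑membered ring closure, and give the cyclohexene-fused lactone with the C13 Weinreb acetamide arm F1. Treatment with LiN(SiMe3)2 (THF, −78 to 0 °C) would then form the C8–C15 bond by transannular Claisen‑type acylation. The two‑carbon bridge can only span the face of ring C that carries the C13 arm, so C8 would be fixed by C13 and C9 and not by a facial preference. The sequence returns to the route at 29 and would also serve if step 18 stalls.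

2. Step 9 (vinyl addition at C9). Facial selectivity rests on a steric contrast between the C1 carbonyl and the C5 side, and the β‑carbon is neopentyl, so low selectivity or incomplete conversion is the risk. Fallback: reagent control in place of substrate control. Setting out from 13, rhodium‑catalysed asymmetric 1,4‑addition of 3 ([Rh(cod)2]BF4, the BINAP or chiral diene enantiomer whose preferred face is the C1 face, toluene/H2O, 90 °C) would give 16 directly and return to the route there; no new compound is involved.

3. Step 14 (allylic alkylation). The reaction may give a low branched‑to‑linear ratio or incomplete catalyst control at C13 in a substrate that carries a nearby stereocentre. Fallback: the C13 stereocentre is made in a small building block and attached by enolate alkylation.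
   - Rhodium‑catalysed addition of 3 to commercial furan‑2(5H)‑one ([Rh(cod)2]BF4, (R)-BINAP) would give (4R)-4-ethenyloxolan-2-one F2.
   - Opening with MeNH(OMe)·HCl and AlMe3 would give (3R)-3-(hydroxymethyl)-N-methoxy-N-methylpent-4-enamide F3.
   - I2, PPh3 and imidazole would give (3R)-3-(iodomethyl)-N-methoxy-N-methylpent-4-enamide F4.
   - Setting out from 16, the lithium enolate of silyl enol ether 22 (made as in step 13) would be alkylated with the iodide (LiN(i-Pr)2, THF/DMPU, −78 to −30 °C) to the alkylated trimethylsilyl enol ether F5. Mild acid would release the C1 ketone and return to the route at 26.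

Further compounds
F1 | step 17 | cyclohexene-fused lactone with the C13 Weinreb acetamide arm (ring C closed, ring D open; C8 epimers) | CC1(C)CC=C(O[Si](C)(C)C(C)(C)C)[C@]2(COC(=O)C3C[C@@H](C=C[C@@H]23)CC(=O)N(C)OC)[C@@H]1CO[Si](C)(C)C(C)(C)C
F0 | step 9 | none | none
F2 | step 14 | (4R)-4-ethenyloxolan-2-one | O1C[C@@H](C=C)CC1=O
F3 | step 14 | (3R)-3-(hydroxymethyl)-N-methoxy-N-methylpent-4-enamide | OC[C@@H](C=C)CC(=O)N(C)OC
F4 | step 14 | (3R)-3-(iodomethyl)-N-methoxy-N-methylpent-4-enamide | IC[C@@H](C=C)CC(=O)N(C)OC
F5 | step 14 | alkylated trimethylsilyl enol ether (C1 silyl enol ether of 26; C8 epimers) | CC1(C)CC=C(O[Si](C)(C)C)[C@]2(COC(=O)C(C[C@@H](C=C)CC(=O)N(C)OC)[C@H]2C=C)[C@@H]1CO[Si](C)(C)C(C)(C)C
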